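The earlier runs and the new flask are calculated for substances that don't exist; scatter was added.

**The pitfall.** Multiplying the starting rate by the hours looks sound, but the readings show the rate sinking. J and X each react with Q on E, two E can park as L, Q also goes to G by itself, and D and Z interconvert.

| flask | J | X | Q | E | remark | time |
|---|---|---|---|---|---|---|
| birch | 0.10 M | 0.10 M | 0.20 M | 4 mM | run made earlier |  |
| elm | 0.10 M | 0.10 M | 0.20 M | 11 mM | run made earlier |  |
| noon | 0.10 M | 0.10 M | 0.200 M | 3.2 mM |  | 40 h |
| summer | 0.10 M | 0.10 M | 0.200 M | 10 mM |  | 40 h |

| run | time / h | X / % | J / % |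
|---|---|---|---|
| birch | 2.50 | 47 | 45 |
| birch | 3.00 | 51 | 42 |
| birch | 5.00 | 47 | 39 |
| birch | 8.00 | 42 | 34 |
| birch | 12.0 | 43 | 32 |
| birch | 20.0 | 38 | 28 |
| birch | 30.0 | 41 | 21 |
| elm | 4.00 | 47 | 34 |
| elm | 8.00 | 41 | 29 |
| elm | 12.0 | 37 | 23 |
| elm | 15.0 | 37 | 23 |
| elm | 20.0 | 37 | 23 |
| elm | 25.0 | 33 | 15 |
| elm | 30.0 | 36 | 16 |

(each reading ± 2 percentage points)

* the flask that ends with the higher excess of X over J among what is left of the two, or "neither" when 2 percentage points or less lies between them (noon / summer / neither)
* excess of X over J among what is left of the two at the end, noon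
* excess of X over J among what is left of the two at the end, summer

- E is single-handed; J and X are mirror images of each other, charged as a racemate, each of them at the stated concentration
- the numbers in the tables scatter by 2 percentage points (one standard deviation)
- reactions considered so far: Q + E + J -> E + D; Q + E + X -> E + Z; 2 E <-> L; Q -> G; D <-> Z
- an excess is below zero if the other one leads

**The clock.** I call p the negative logarithm of the fraction of J left. J and X meet the same [Q] and [E], so those cancel from the ratio of their rates, however the curve bends. The last two elm readings give 3.15 for the logarithm of J left over that of X left, the selectivity factor. Dividing p by it gives X's own logarithm, so p yields the excess of X over J.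

**Main step.** The first three birch readings give p rising by 0.0503 h⁻¹. If that rate held steady and followed E in proportion, noon would reach a p of 1.61, an excess of 50.0 %.

**Adding parking.** Elm holds 2.75 times the E of birch, yet over their shared times its p is up 1.42 times. That is a power of 0.347 in E, as parking suggests. Noon's p becomes 1.86 and its excess 56.2 %.

**Adding Q's fall.** Between 8.00 h and 30.0 h, birch's rate is down to 0.0219 h⁻¹. Elm's falls from 0.0964 h⁻¹ to 0.0270 h⁻¹. Read as exponential falls, these are 0.0504 h⁻¹ for birch and a faster 0.0748 h⁻¹ for elm. I replace each curve by its mean over 40 h: 43.0 % of the start for noon, using birch's fall, and 31.7 % for summer, using elm's. I reckon noon at a p of 0.801, an excess of 26.7 %. Summer, reckoned from elm's rate, comes out at 1.18, an excess of 38.4 %. I commit to summer, 12 percentage points ahead against a margin of 2 points.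

**The result.** The forecast names summer, with 26 % for noon and 39 % for summer, close to my numbers but not the same, and reads the runs as “most catalyst being parked as inactive dimer L”. The flasks give 25.7 % for noon and 37.9 % for summer, so summer leads.

    Q + E + J → E + D (k = 530 L² mol⁻² h⁻¹)
    Q + E + X → E + Z (k = 180 L² mol⁻² h⁻¹)
    2 E ⇌ L, settled at all times (K = 6800 L mol⁻¹)
    Q → G (k = 0.0280 h⁻¹)
    D ⇌ Z (k = 0.120 h⁻¹)

**Factor reused.** The difference in concentration of E is the main reason summer stands above noon: with that difference taken away, summer at noon's E gives 25.7 % instead of 37.9 %. The factor carries over. Summer's 30 % of J left gives 68.1 % of X left, against 66 % in the flask, and an excess of 38.8 %. Summer's neighbour with 0.040 M of E keeps 16 % of J, which gives 55.4 % of X left and an excess of 56.1 %; that flask ends at 54.7 %.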